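**Plan**

Retrosynthesis cuts, in order: the C6–O angelate bond; C14=C15 and C12=C13 (two Wittig reactions on a lactol); the C8–O bond (a γ-lactone made by C–H oxidation and used as a temporary ring); then C3–C4 and C1–C10 together in one [3+3] annulation, which leaves a ring B cyclohexenone.
The annulation rests on the C6 oxygen: as a ketone it makes C5 the acyl-bearing centre of a 2-acylallyl unit C4–C5–C10 in ring B, so the two quaternary carbons of ring A are electrophilic in turn and C1–C2–C3 arrive as the propene-1,3-diyl equivalent (E)-1,3-bis(trimethylsilyl)propene.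
Forward: ring B is made first (arene hydrogenation, desymmetrisation, Saegusa–Ito oxidation, C4 unit by bromination, Stille coupling and HCl addition); ring A follows by the annulation; then the lactone ring, the diene side chain and the ester.
Stereochemistry: all-cis arene hydrogenation fixes C8 and C9 relative to each other and a chiral lithium amide makes this absolute; C10 and C5 follow from C8 and C9 in the key step; C6 comes from dissolving-metal reduction (equatorial alcohol); the C8 oxygen from C–H oxidation with retention; the E alkene from a stabilised ylide; the Z ester from angelic acid.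
Helpers removed later: the C2=C3 alkene (step 11), the acetate and the lactone ring (steps 16 and 17).

Key step: step 10

Numbering: labdane numbering is used for ring B and the bicyclic compounds (ring A: C1–C5 and C10; ring B: C5–C10; C11 and C12 on C9; C17 on C8; C18 and C19 on C4; C20 on C10); in all bicyclic compounds the C17 and C20 methyl groups are β.
Assumption: lithium (S,S)-bis(1-phenylethyl)amide is taken to remove the axial proton on the carbon that becomes C5 of ketone 4; if the sense of induction is the opposite one, the (R,R)-amide is used.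

Step 1
Reactants: 1 4-bromo-3,5-dimethylphenol
Product: 2 methyl (4-hydroxy-2,6-dimethylphenyl)acetate
Conditions: Zn, BrCH2CO2Me, THF (gives BrZnCH2CO2Me, 2.3 equiv); then 1, Pd(dba)2, P(t-Bu)3, THF, 60 °C; aq NH4Cl
Reagents that add atoms: methyl bromoacetate, COC(=O)CBr
Why: Palladium-catalysed arylation of a Reformatsky (zinc ester enolate) reagent tolerates the free phenol and the two ortho methyl groups and puts the C11–C12 acetate arm on the future C9, and no stereocenter is formed.

Step 2
Reactants: 2 methyl (4-hydroxy-2,6-dimethylphenyl)acetate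
Product: 3 methyl 2-(all-cis-4-hydroxy-2,6-dimethylcyclohexyl)acetate (meso)
Conditions: H2 (60 bar), 5% Rh/Al2O3, MeOH, 50 °C
Reagents that add atoms: none
Why: Heterogeneous arene hydrogenation over rhodium delivers all hydrogens to one face of the ring, so the two methyl groups, the acetate arm and the hydroxyl should end up all-cis, which fixes the cis relation of the future C8 methyl group and C9 side chain in a meso compound.

Step 3
Reactants: 3 methyl 2-(all-cis-4-hydroxy-2,6-dimethylcyclohexyl)acetate
Product: 4 methyl 2-(all-cis-2,6-dimethyl-4-oxocyclohexyl)acetate (meso)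
Conditions: NaOCl, TEMPO (5 mol%), KBr, NaHCO3, CH2Cl2/H2O, 0 °C
Reagents that add atoms: none
Why: TEMPO-catalysed hypochlorite oxidation converts the secondary alcohol into the ketone without touching the ester or the three stereocenters, none of which is α to the new carbonyl group.

Step 4
Reactants: 4 methyl 2-(all-cis-2,6-dimethyl-4-oxocyclohexyl)acetate
Product: 5 methyl 2-[(1S,2S,6S)-2,6-dimethyl-4-(trimethylsilyloxy)cyclohex-3-en-1-yl]acetate
Conditions: (S,S)-bis(1-phenylethyl)amine, n-BuLi, LiCl, THF, −78 °C; then Me3SiCl and 4, −100 °C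
Reagents that add atoms: chlorotrimethylsilane, C[Si](C)(C)Cl
Why: Enantiotopic-group-selective deprotonation of the meso ketone by a chiral lithium amide with internal silyl quench, the reaction type established for cis-3,5-dimethylcyclohexanone, should give one enantiomer of the silyl enol ether and so turn the relative configuration of C8 and C9 into an absolute one.

Step 5
Reactants: 5 methyl 2-[(1S,2S,6S)-2,6-dimethyl-4-(trimethylsilyloxy)cyclohex-3-en-1-yl]acetate
Product: 6 methyl 2-[(1S,6S)-2,6-dimethyl-4-oxocyclohex-2-en-1-yl]acetate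
Conditions: Pd(OAc)2 (1.05 equiv), MeCN, rt
Reagents that add atoms: none
Why: Saegusa–Ito oxidation turns the regiodefined silyl enol ether into the enone by β-hydride elimination of the palladium enolate towards the methyl-bearing carbon, which becomes the sp2 carbon C10 while C8 and C9 keep their cis configuration.

Step 6
Reactants: 6 methyl 2-[(1S,6S)-2,6-dimethyl-4-oxocyclohex-2-en-1-yl]acetate
Product: 8 methyl 2-[(1S,6S)-3-bromo-2,6-dimethyl-4-oxocyclohex-2-en-1-yl]acetate, via dibromo ketone 7 (not isolated)
Conditions: Br2, CH2Cl2, 0 °C; then Et3N, 0 °C to rt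
Reagents that add atoms: bromine, BrBr
Why: Bromine addition to the enone followed by amine-induced loss of HBr is the standard route to 2-bromo-3-methylcyclohex-2-enones and places the halide on C5 for the cross-coupling without touching a stereocenter.

Step 7
Reactants: 8 methyl 2-[(1S,6S)-3-bromo-2,6-dimethyl-4-oxocyclohex-2-en-1-yl]acetate
Product: 9 methyl 2-[(1S,6S)-2,6-dimethyl-4-oxo-3-(prop-1-en-2-yl)cyclohex-2-en-1-yl]acetate
Conditions: CH2=C(CH3)SnBu3, Pd(PPh3)4 (5 mol%), CuI (10 mol%), DMF, 60 °C
Reagents that add atoms: tributyl(prop-1-en-2-yl)stannane, C=C(C)[Sn](CCCC)(CCCC)CCCC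
Why: Stille coupling of the α-bromoenone under neutral, copper-assisted conditions attaches the isopropenyl group (C4 with C18 and C19) to C5 without a base that could start isomerisation of the cross-conjugated dienone towards a phenol.

Step 8
Reactants: 9 methyl 2-[(1S,6S)-2,6-dimethyl-4-oxo-3-(prop-1-en-2-yl)cyclohex-2-en-1-yl]acetate
Product: 10 methyl 2-[(1S,6S)-3-(2-chloropropan-2-yl)-2,6-dimethyl-4-oxocyclohex-2-en-1-yl]acetate
Conditions: HCl (2 M in Et2O, 1.2 equiv), CH2Cl2, −40 to 0 °C; solvent removed cold, used crude
Reagents that add atoms: hydrogen chloride, Cl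
Why: Markovnikov addition of HCl to the 1,1-disubstituted alkene should give the tertiary allylic chloride, the leaving group that makes C4–C5–C10 a 2-acylallyl electrophile, and no stereocenter is formed.

Step 9
Reactants: 11 allyltrimethylsilane
Product: 13 (E)-1,3-bis(trimethylsilyl)propene, via silylallyllithium 12 (not isolated)
Conditions: s-BuLi, TMEDA, THF, −78 to −30 °C; then Me3SiCl, −78 °C to rt
Reagents that add atoms: chlorotrimethylsilane, C[Si](C)(C)Cl
Why: Deprotonation of allyltrimethylsilane and silylation of the allyl anion at its γ-carbon is the known preparation of this E-configured bis-silane, which serves as a propene-1,3-diyl dianion equivalent.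

Step 10
Reactants: 10 methyl 2-[(1S,6S)-3-(2-chloropropan-2-yl)-2,6-dimethyl-4-oxocyclohex-2-en-1-yl]acetate; 13 (E)-1,3-bis(trimethylsilyl)propene
Product: 16 methyl (5αH,8αH,9αH)-6-oxo-13,14,15,16-tetranorlabd-2-en-12-oate, via silylallyl enone 14 (not isolated), via titanium enolate 15 (not isolated)
Conditions: TiCl4 (2.2 equiv), CH2Cl2, −78 to −30 °C; then aq NaHCO3
Reagents that add atoms: none
Why: Proposed new method: TiCl4 should ionise the tertiary chloride of 10 to a 2-acylallyl cation spread over C4–C5–C10; the γ-carbon of bis-silane 13 attacks its less hindered terminus C4 with loss of Me3SiCl (bond C3–C4), and the α-silylallyl group of 14 then adds through its CH2 terminus to the TiCl4-activated enone carbon C10 (bond C1–C10), loss of the second silyl group leaving the C2=C3 alkene and titanium enolate 15, which is protonated on work-up. The closest known reaction types are the Lewis-acid coupling of tertiary alkyl chlorides with allylsilanes, the intramolecular Hosomi–Sakurai conjugate addition, the use of 1,3-bis(trimethylsilyl)propene as a propene-1,3-diyl dianion equivalent towards aldehydes and, with reversed polarity, the α,α′-annulation of enamines with 2-(bromomethyl)acrylates; their union as a [3+3] annulation on a 2-acylallyl unit has not been shown. Ring A closes in a 6-endo-trig conjugate addition in which both enone carbons (C5, C10) and both allylsilane carbons (C1, C2) lie in the new ring. C10 is set by axial attack on the ring B enone anti to the pseudoaxial C9 side chain and trans to the pseudoequatorial C8 methyl group, which puts C1 on the α face and the C20 methyl group on the β face; C5 is set on quench by protonation of 15 from the α face, away from the axial methyl groups on C4 and C10, which gives the trans ring fusion. The step needs ring closure to outrun proton loss from the cation (which would lead towards a phenol), a second intermolecular allylation and capture of C10 by the ester; low temperature, base-free conditions, the six-membered transition state and TiCl4 complexation of the ester should secure this. If conjugate addition at C10 comes first, chloride loss from the enolate and ring closure at C4 give the C1=C2 isomer, which converges with 16 in step 11.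

Step 11
Reactants: 16 methyl (5αH,8αH,9αH)-6-oxo-13,14,15,16-tetranorlabd-2-en-12-oate
Product: 17 methyl (5αH,8αH,9αH)-6-oxo-13,14,15,16-tetranorlabdan-12-oate
Conditions: H2 (1 atm), Pd/C (10%), EtOAc, rt
Reagents that add atoms: none
Why: Catalytic hydrogenation saturates the cis-disubstituted C2=C3 alkene, the helper left by the annulation, while the hindered ketone and the ester remain.

Step 12
Reactants: 17 methyl (5αH,8αH,9αH)-6-oxo-13,14,15,16-tetranorlabdan-12-oate
Product: 18 (5αH,8αH,9αH)-6-oxo-13,14,15,16-tetranorlabdan-12-oic acid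
Conditions: LiOH, THF/H2O, 0 °C to rt; then 1 M HCl
Reagents that add atoms: lithium hydroxide, [Li+].[OH-]
Why: Saponification of the unhindered methyl ester frees the C12 carboxylic acid needed later as directing group, the C5 hydrogen being shielded from enolisation by the two flanking quaternary carbons.

Step 13
Reactants: 18 (5αH,8αH,9αH)-6-oxo-13,14,15,16-tetranorlabdan-12-oic acid
Product: 19 (5αH,8αH,9αH)-6α-hydroxy-13,14,15,16-tetranorlabdan-12-oic acid
Conditions: Li (excess), NH3(l)/THF, −78 °C; then NH4Cl; 1 M HCl
Reagents that add atoms: none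
Why: Dissolving-metal reduction of the hindered ketone should give the thermodynamically preferred equatorial alcohol, here 6α, because an axial 6β-hydroxyl would be syn-axial to the methyl groups on C4 and C10, while the carboxylate is inert.

Step 14
Reactants: 19 (5αH,8αH,9αH)-6α-hydroxy-13,14,15,16-tetranorlabdan-12-oic acid
Product: 20 (5αH,8αH,9αH)-6α-acetoxy-13,14,15,16-tetranorlabdan-12-oic acid
Conditions: Ac2O, pyridine, DMAP (cat.), rt; then H2O
Reagents that add atoms: acetic anhydride, CC(=O)OC(C)=O
Why: Acetylation masks the secondary alcohol as an electron-poor ester, which protects its carbinol C–H from the oxidant of the next step, the mixed anhydride formed at the acid being hydrolysed on work-up.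

Step 15
Reactants: 20 (5αH,8αH,9αH)-6α-acetoxy-13,14,15,16-tetranorlabdan-12-oic acid
Product: 21 6α-acetoxy-13,14,15,16-tetranorlabdan-12,8α-olide (6α-acetoxysclareolide)
Conditions: [Fe((S,S)-PDP)(MeCN)2](SbF6)2 (three portions of 5 mol%; PDP = N,N′-bis(2-pyridylmethyl)-2,2′-bipyrrolidine), H2O2 (50% aq, slow addition), MeCN, rt
Reagents that add atoms: hydrogen peroxide, OO (source of the C8 oxygen when lactonisation follows hydroxylation)
Why: Carboxylate-directed γ-C–H lactonisation with a non-haem iron catalyst and H2O2 should oxidise the only γ C–H bond of the acid, the equatorial tertiary C8–H, with retention of configuration, which places oxygen on the α face of C8 and closes the trans-fused γ-lactone as a temporary ring.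

Step 16
Reactants: 21 6α-acetoxy-13,14,15,16-tetranorlabdan-12,8α-olide
Product: 22 8α,12-epoxy-13,14,15,16-tetranorlabdane-6α,12-diol (lactol; both C12 anomers)
Conditions: i-Bu2AlH (4 equiv), CH2Cl2, −78 °C; aq potassium sodium tartrate
Reagents that add atoms: none
Why: Low-temperature reduction with i-Bu2AlH stops at the lactol, as it does for related trans-fused γ-lactones, and removes the acetate in the same operation.

Step 17
Reactants: 22 8α,12-epoxy-13,14,15,16-tetranorlabdane-6α,12-diol
Product: 23 (12E)-6α,8α-dihydroxy-15-norlabd-12-en-14-al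
Conditions: Ph3P=C(CH3)CHO, toluene, 100 °C
Reagents that add atoms: 2-(triphenylphosphoranylidene)propanal, CC(C=O)=P(c1ccccc1)(c1ccccc1)c1ccccc1
Why: Wittig reaction of the open hydroxy aldehyde form of the lactol with the stabilised α-methyl ylide forms the trisubstituted C12=C13 alkene with E geometry and frees the tertiary C8 hydroxyl.

Step 18
Reactants: 23 (12E)-6α,8α-dihydroxy-15-norlabd-12-en-14-al
Product: 24 (12E)-labda-12,14-diene-6α,8α-diol
Conditions: Ph3PCH3Br, KOt-Bu (excess), THF, 0 °C to rt
Reagents that add atoms: methyltriphenylphosphonium bromide, C[P+](c1ccccc1)(c1ccccc1)c1ccccc1.[Br-]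
Why: Wittig methylenation of the enal with an excess of the non-stabilised ylide completes the 1,3-diene without disturbing the C12=C13 geometry.

Step 19
Reactants: 24 (12E)-labda-12,14-diene-6α,8α-diol
Product: 25 (12E)-8α-hydroxylabda-12,14-dien-6α-yl (2Z)-2-methylbut-2-enoate (CNP0582767.1)
Conditions: angelic acid, 2,4,6-trichlorobenzoyl chloride, Et3N, toluene, rt; then 24, toluene, 80 °C
Reagents that add atoms: angelic acid, C/C=C(/C)C(=O)O
Why: Acylation through the mixed 2,4,6-trichlorobenzoic anhydride of angelic acid without a nucleophilic catalyst is the Yamaguchi-type protocol that keeps the Z geometry of the angelate, and it should take the secondary 6α-hydroxyl in preference to the tertiary 8α-hydroxyl.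

**Compound list**

1 | 4-bromo-3,5-dimethylphenol | Cc1cc(O)cc(C)c1Br | starting material
2 | methyl (4-hydroxy-2,6-dimethylphenyl)acetate | COC(=O)Cc1c(C)cc(O)cc1C | intermediate
3 | methyl 2-(all-cis-4-hydroxy-2,6-dimethylcyclohexyl)acetate (meso) | COC(=O)C[C@@H]1[C@H](C)C[C@H](O)C[C@@H]1C | intermediate
4 | methyl 2-(all-cis-2,6-dimethyl-4-oxocyclohexyl)acetate (meso) | COC(=O)C[C@@H]1[C@H](C)CC(=O)C[C@@H]1C | intermediate
5 | methyl 2-[(1S,2S,6S)-2,6-dimethyl-4-(trimethylsilyloxy)cyclohex-3-en-1-yl]acetate | COC(=O)C[C@@H]1[C@H](C)C=C(O[Si](C)(C)C)C[C@@H]1C | intermediate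
6 | methyl 2-[(1S,6S)-2,6-dimethyl-4-oxocyclohex-2-en-1-yl]acetate (side chain and 6-methyl cis) | COC(=O)C[C@@H]1C(C)=CC(=O)C[C@@H]1C | intermediate
7 | methyl 2-[(1S,6S)-2,3-dibromo-2,6-dimethyl-4-oxocyclohexyl]acetate (anti dibromide, C–Br centres not defined) | COC(=O)C[C@@H]1C(C)(Br)C(Br)C(=O)C[C@@H]1C | intermediate
8 | methyl 2-[(1S,6S)-3-bromo-2,6-dimethyl-4-oxocyclohex-2-en-1-yl]acetate | COC(=O)C[C@@H]1C(C)=C(Br)C(=O)C[C@@H]1C | intermediate
9 | methyl 2-[(1S,6S)-2,6-dimethyl-4-oxo-3-(prop-1-en-2-yl)cyclohex-2-en-1-yl]acetate | COC(=O)C[C@@H]1C(C)=C(C(C)=C)C(=O)C[C@@H]1C | intermediate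
10 | methyl 2-[(1S,6S)-3-(2-chloropropan-2-yl)-2,6-dimethyl-4-oxocyclohex-2-en-1-yl]acetate | COC(=O)C[C@@H]1C(C)=C(C(C)(C)Cl)C(=O)C[C@@H]1C | intermediate
11 | allyltrimethylsilane | C=CC[Si](C)(C)C | starting material
12 | [1-(trimethylsilyl)allyl]lithium | C=CC([Li])[Si](C)(C)C | intermediate
13 | (E)-1,3-bis(trimethylsilyl)propene | C[Si](C)(C)C/C=C/[Si](C)(C)C | intermediate
14 | methyl 2-[(1S,6S)-2,6-dimethyl-3-[2-methyl-3-(trimethylsilyl)pent-4-en-2-yl]-4-oxocyclohex-2-en-1-yl]acetate (silyl-bearing carbon not defined) | COC(=O)C[C@@H]1C(C)=C(C(C)(C)C(C=C)[Si](C)(C)C)C(=O)C[C@@H]1C | intermediate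
15 | methyl (8αH,9αH)-6-(trichlorotitanoxy)-13,14,15,16-tetranorlabda-2,5-dien-12-oate | COC(=O)C[C@@H]1[C@@]2(C)CC=CC(C)(C)C2=C(O[Ti](Cl)(Cl)Cl)C[C@@H]1C | intermediate
16 | methyl (5αH,8αH,9αH)-6-oxo-13,14,15,16-tetranorlabd-2-en-12-oate | COC(=O)C[C@@H]1[C@@]2(C)CC=CC(C)(C)[C@@H]2C(=O)C[C@@H]1C | intermediate
17 | methyl (5αH,8αH,9αH)-6-oxo-13,14,15,16-tetranorlabdan-12-oate | COC(=O)C[C@@H]1[C@@]2(C)CCCC(C)(C)[C@@H]2C(=O)C[C@@H]1C | intermediate
18 | (5αH,8αH,9αH)-6-oxo-13,14,15,16-tetranorlabdan-12-oic acid | OC(=O)C[C@@H]1[C@@]2(C)CCCC(C)(C)[C@@H]2C(=O)C[C@@H]1C | intermediate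
19 | (5αH,8αH,9αH)-6α-hydroxy-13,14,15,16-tetranorlabdan-12-oic acid | OC(=O)C[C@@H]1[C@@]2(C)CCCC(C)(C)[C@@H]2[C@@H](O)C[C@@H]1C | intermediate
20 | (5αH,8αH,9αH)-6α-acetoxy-13,14,15,16-tetranorlabdan-12-oic acid | OC(=O)C[C@@H]1[C@@]2(C)CCCC(C)(C)[C@@H]2[C@@H](OC(C)=O)C[C@@H]1C | intermediate
21 | 6α-acetoxy-13,14,15,16-tetranorlabdan-12,8α-olide (6α-acetoxysclareolide) | O=C1C[C@@H]2[C@@]3(C)CCCC(C)(C)[C@@H]3[C@@H](OC(C)=O)C[C@@]2(C)O1 | intermediate
22 | 8α,12-epoxy-13,14,15,16-tetranorlabdane-6α,12-diol (lactol, C12 not defined) | OC1C[C@@H]2[C@@]3(C)CCCC(C)(C)[C@@H]3[C@@H](O)C[C@@]2(C)O1 | intermediate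
23 | (12E)-6α,8α-dihydroxy-15-norlabd-12-en-14-al | O=C/C(C)=C/C[C@@H]1[C@@]2(C)CCCC(C)(C)[C@@H]2[C@@H](O)C[C@@]1(C)O | intermediate
24 | (12E)-labda-12,14-diene-6α,8α-diol | C=C/C(C)=C/C[C@@H]1[C@@]2(C)CCCC(C)(C)[C@@H]2[C@@H](O)C[C@@]1(C)O | intermediate
25 | (12E)-8α-hydroxylabda-12,14-dien-6α-yl (2Z)-2-methylbut-2-enoate (CNP0582767.1) | C=C/C(C)=C/C[C@@H]1[C@@]2(C)CCCC(C)(C)[C@@H]2[C@@H](OC(=O)/C(C)=C\C)C[C@@]1(C)O | target

**Count and risks**

Total step count: 19. Longest linear sequence: 18 steps (steps 1–8 and 10–19); step 9 is a one-step branch.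

Steps most likely to fail:

Step 10 (Proposed new method). What may go wrong: proton loss from the 2-acylallyl cation (leading towards aromatisation), or a second intermolecular allylation that outruns ring closure. Fallback with known chemistry: the two ring A bonds are made one at a time and the ring is closed by metathesis. It sets out from 10. TiCl4-mediated coupling with allyltrimethylsilane (CH2Cl2, −78 °C) should give the C4-allylated enone methyl 2-[(1S,6S)-2,6-dimethyl-3-(2-methylpent-4-en-2-yl)-4-oxocyclohex-2-en-1-yl]acetate F1. Copper-mediated conjugate addition of CH2=CHMgBr (CuBr·SMe2, Me3SiCl, THF, −78 °C, then dilute acid), trans to the C8 methyl group, should give the C10-vinyl ketone methyl 2-[2,6-dimethyl-3-(2-methylpent-4-en-2-yl)-4-oxo-2-vinylcyclohexyl]acetate F2. Ring-closing metathesis with the second-generation Grubbs catalyst (CH2Cl2, 40 °C) should give the C1=C2 alkene methyl (5αH,8αH,9αH)-6-oxo-13,14,15,16-tetranorlabd-1-en-12-oate F3, which is hydrogenated (H2, Pd/C) to 17, where the route is rejoined.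

Step 15. What may go wrong: undirected oxidation of ring A methylene groups, or over-oxidation, instead of lactonisation at C8.

Step 19. What may go wrong: isomerisation of the angelate double bond from Z to E during acylation, or sluggish acylation of the hindered alcohol. Fallback: it sets out from 24. Carbodiimide esterification (DCC, DMAP, CH2Cl2) with 2-(diphenoxyphosphoryl)propanoic acid should give the phosphonate ester (12E)-8α-hydroxylabda-12,14-dien-6α-yl 2-(diphenoxyphosphoryl)propanoate F4. A Z-selective Horner–Wadsworth–Emmons olefination with acetaldehyde (NaH, THF, −78 °C) then builds the angelate double bond on the substrate and gives 25.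

Further compounds
F1 | step 10 | methyl 2-[(1S,6S)-2,6-dimethyl-3-(2-methylpent-4-en-2-yl)-4-oxocyclohex-2-en-1-yl]acetate | COC(=O)C[C@@H]1C(C)=C(C(C)(C)CC=C)C(=O)C[C@@H]1C
F2 | step 10 | methyl 2-[2,6-dimethyl-3-(2-methylpent-4-en-2-yl)-4-oxo-2-vinylcyclohexyl]acetate (vinyl α on C10, 5α-H, C8 and C9 as in 10) | COC(=O)C[C@@H]1[C@@](C)(C=C)[C@H](C(C)(C)CC=C)C(=O)C[C@@H]1C
F3 | step 10 | methyl (5αH,8αH,9αH)-6-oxo-13,14,15,16-tetranorlabd-1-en-12-oate | COC(=O)C[C@@H]1[C@@]2(C)C=CCC(C)(C)[C@@H]2C(=O)C[C@@H]1C
F4 | step 19 | (12E)-8α-hydroxylabda-12,14-dien-6α-yl 2-(diphenoxyphosphoryl)propanoate | C=C/C(C)=C/C[C@@H]1[C@@]2(C)CCCC(C)(C)[C@@H]2[C@@H](OC(=O)C(C)P(=O)(Oc3ccccc3)Oc3ccccc3)C[C@@]1(C)O
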